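**Plan**

1. The ketone is cut between its carbonyl carbon and the methylidene-bearing carbon (alkenylchromium addition to an aryloxyacetaldehyde, then oxidation). This gives a 2-bromoallyl butenolide and a coumarin aldehyde.
2. The butenolide (O1, C2 carbonyl, C3 methyl-bearing, C4, C5 stereocentre) is cut at C2–C3 and C2–O1. The lactone carbonyl C2 lies between alkene carbon C3 and ring oxygen O1, so it is one CO inserted between a C3–I bond and the C5 hydroxyl of a Z-iodoalkenol in which these groups are cis.
3. The iodoalkenol is cut at the C5–CH2 bond (2-bromoallylboration of (Z)-3-iodobut-2-enal); the enal comes from but-2-yn-1-ol.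
4. Forward: the chain is built from but-2-yn-1-ol and allene, the butenolide ring is closed (the only ring made; the coumarin is bought), the coumarin aldehyde is joined, and the carbinol is oxidised.
5. Stereochemistry: C5 (R) comes from reagent-controlled allylboration with isopinocampheyl groups from (−)-α-pinene. The Z geometry comes from hydroxyl-directed trans-hydroalumination and iodination. The carbinol centre formed in the chromium coupling is uncontrolled and is removed by oxidation.

Key step: step 4

Assumption: the 2-bromoallyl borane is taken to show the same facial preference as the parent allyl reagent (isopinocampheyl groups from (−)-α-pinene give Re-face attack), and B-bromodiisopinocampheylborane is prepared beforehand from (−)-α-pinene and BH2Br·SMe2 and used as a stock solution.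

**Route**

Step 1
Reactants: 1 but-2-yn-1-ol
Product: 3 (Z)-3-iodobut-2-en-1-ol, via cyclic alkenylalanate 2 (not isolated)
Conditions: NaAlH2(OCH2CH2OMe)2 (Red-Al), THF, 0 °C → rt; EtOAc; then I2, THF, −78 → 0 °C
Reagents that add atoms: iodine, SMILES II
Why: Hydroxyl-directed trans-hydroalumination of the propargylic alcohol (Red-Al reduction) puts hydride on C2 and aluminium on C3 inside a five-membered alanate, and iodinolysis of the C–Al bond with retention should give the alkenyl iodide with iodine cis to the CH2OH carbon (Z); no stereocentre is formed.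

Step 2
Reactants: 3 (Z)-3-iodobut-2-en-1-ol
Product: 4 (Z)-3-iodobut-2-enal
Conditions: MnO2, CH2Cl2, rt, dark; used at once
Reagents that add atoms: none
Why: Allylic oxidation with MnO2 is neutral, heterogeneous and selective for allylic alcohols, so the alkenyl iodide and its Z geometry should be kept; no stereocentre is formed.

Step 3
Reactants: 4 (Z)-3-iodobut-2-enal; 5 allene
Product: 8 (2Z,4R)-6-bromo-2-iodohepta-2,6-dien-4-ol, via (2-bromoallyl)diisopinocampheylborane 6 (not isolated), via dienyl diisopinocampheylborinate 7 (not isolated)
Conditions: Ipc2BBr [from (−)-α-pinene], 5, CH2Cl2, −78 → 0 °C; then 4, Et2O, −78 °C; NaOH, H2O2, 0 °C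
Reagents that add atoms: B-bromodiisopinocampheylborane from (−)-α-pinene, SMILES BrB([C@H]1C[C@H]2C[C@@H]([C@@H]1C)C2(C)C)[C@H]1C[C@H]2C[C@@H]([C@@H]1C)C2(C)C
Why: Bromoboration of allene gives the 2-bromoallylborane, which adds to the aldehyde in a Brown-type asymmetric allylboration through a chair Zimmerman–Traxler transition state in which the isopinocampheyl groups from (−)-α-pinene should direct the allyl group to the Re face of the formyl group and set the carbinol carbon as R (reagent control), after which alkaline H2O2 cleaves the borinate.

Step 4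
Reactants: 8 (2Z,4R)-6-bromo-2-iodohepta-2,6-dien-4-ol; 9 carbon monoxide
Product: 10 (R)-5-(2-bromoprop-2-en-1-yl)-3-methylfuran-2(5H)-one
Conditions: Pd(PPh3)4 (5 mol%), K2CO3, CO (1 atm), THF, 25 °C
Reagents that add atoms: none
Why: Zerovalent palladium adds oxidatively to the alkenyl C–I bond of 8 with retention of the Z geometry, CO inserts to give an alkenoylpalladium species, and the cis-disposed hydroxyl, assisted by carbonate, attacks the acyl carbon to release lactone 10 and return the catalyst. The closest known reaction type is the palladium-catalysed carbonylative lactonisation of (Z)-3-iodoallylic alcohols to but-2-enolides, an intramolecular alkoxycarbonylation. The butenolide ring closes by 5-exo-trig attack of oxygen on the acylpalladium carbon (equivalently C–O reductive elimination from a six-membered palladacycle), forming the C2–C3 and C2–O1 bonds of the lactone. No new stereocentre is formed: lactone C5 is the carbinol carbon of 8, its C–O bond is never broken, and the R configuration should be carried through. The step needs oxidative addition at C–I in preference to the alkenyl C–Br bond, which the weaker C–I bond and the 25 °C temperature should secure, and it needs CO insertion to outrun Heck-type cyclisation onto the bromoalkene, which the CO atmosphere and the adjacent hydroxyl favour. The Z geometry fixed in step 1 holds the hydroxyl and the acyl group on the same side of the alkene, and the mild heterogeneous carbonate base is chosen to spare the γ-hydrogen at C5 of the product.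

Step 5
Reactants: 11 7-hydroxy-8-methoxycoumarin; 12 bromoacetaldehyde diethyl acetal
Product: 13 7-(2,2-diethoxyethoxy)-8-methoxy-2H-chromen-2-one
Conditions: K2CO3, KI (cat.), DMF, 90 °C
Reagents that add atoms: none
Why: Williamson ether synthesis of the acidic coumarin phenol with a primary bromide under iodide catalysis, under anhydrous conditions that leave the coumarin lactone closed; no stereocentre is formed.

Step 6
Reactants: 13 7-(2,2-diethoxyethoxy)-8-methoxy-2H-chromen-2-one
Product: 14 2-[(8-methoxy-2-oxo-2H-chromen-7-yl)oxy]acetaldehyde
Conditions: TFA, H2O, CH2Cl2, rt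
Reagents that add atoms: water, SMILES O
Why: Acid-catalysed acetal hydrolysis at room temperature should free the aldehyde while the aryl ether and coumarin are stable and the conditions are too mild for Friedel–Crafts closure to a furocoumarin; no stereocentre is formed.

Step 7
Reactants: 10 (R)-5-(2-bromoprop-2-en-1-yl)-3-methylfuran-2(5H)-one; 14 2-[(8-methoxy-2-oxo-2H-chromen-7-yl)oxy]acetaldehyde
Product: 16 7-{[2-hydroxy-3-methylidene-4-[(2R)-4-methyl-5-oxo-2,5-dihydrofuran-2-yl]butyl]oxy}-8-methoxy-2H-chromen-2-one (both carbinol epimers), via alkenylchromium dichloride 15 (not isolated)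
Conditions: CrCl2 (4 equiv), NiCl2 (2 mol%), DMSO, rt
Reagents that add atoms: none
Why: In the Nozaki–Hiyama–Kishi reaction nickel inserts into the alkenyl C–Br bond and transmetallates to chromium, and the alkenylchromium species adds to the aldehyde but not to the butenolide or coumarin carbonyls; the new carbinol centre is formed without control and is removed in step 8, while C5 of the butenolide is untouched under these non-basic conditions.

Step 8
Reactants: 16 allylic alcohol (both carbinol epimers)
Product: 17 8-methoxy-7-{[3-methylidene-4-[(2R)-4-methyl-5-oxo-2,5-dihydrofuran-2-yl]-2-oxobutyl]oxy}-2H-chromen-2-one (target, CNP0262059.1)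
Conditions: Dess–Martin periodinane, NaHCO3, CH2Cl2, 0 °C → rt
Reagents that add atoms: none
Why: Dess–Martin oxidation converts the secondary allylic alcohol to the enone under buffered, near-neutral conditions that should leave the γ-stereocentre of the butenolide, the exocyclic alkene and the coumarin unchanged, and both epimers of 16 converge on one ketone.

**Compound list**

1 | but-2-yn-1-ol | CC#CCO | starting material
2 | sodium 2,2-bis(2-methoxyethoxy)-3-methyl-2,5-dihydro-1,2-oxaaluminol-2-uide (five-membered ring O–Al–C(CH3)=CH–CH2) | [Na+].CC1=CCO[Al-]1(OCCOC)OCCOC | intermediate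
3 | (Z)-3-iodobut-2-en-1-ol | C/C(I)=C/CO | intermediate
4 | (Z)-3-iodobut-2-enal | C/C(I)=C/C=O | intermediate
5 | allene (propa-1,2-diene) | C=C=C | starting material
6 | (2-bromoprop-2-en-1-yl)diisopinocampheylborane, isopinocampheyl groups from (−)-α-pinene | C=C(Br)CB([C@H]1C[C@H]2C[C@@H]([C@@H]1C)C2(C)C)[C@H]1C[C@H]2C[C@@H]([C@@H]1C)C2(C)C | intermediate
7 | (2Z,4R)-6-bromo-2-iodohepta-2,6-dien-4-yl diisopinocampheylborinate | C=C(Br)C[C@@H](OB([C@H]1C[C@H]2C[C@@H]([C@@H]1C)C2(C)C)[C@H]1C[C@H]2C[C@@H]([C@@H]1C)C2(C)C)/C=C(/C)I | intermediate
8 | (2Z,4R)-6-bromo-2-iodohepta-2,6-dien-4-ol | C=C(Br)C[C@@H](O)/C=C(/C)I | intermediate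
9 | carbon monoxide | [C-]#[O+] | starting material
10 | (R)-5-(2-bromoprop-2-en-1-yl)-3-methylfuran-2(5H)-one | C=C(Br)C[C@@H]1C=C(C)C(=O)O1 | intermediate
11 | 7-hydroxy-8-methoxycoumarin | Oc1ccc2ccc(=O)oc2c1OC | starting material
12 | bromoacetaldehyde diethyl acetal (2-bromo-1,1-diethoxyethane) | CCOC(CBr)OCC | starting material
13 | 7-(2,2-diethoxyethoxy)-8-methoxy-2H-chromen-2-one | CCOC(COc1ccc2ccc(=O)oc2c1OC)OCC | intermediate
14 | 2-[(8-methoxy-2-oxo-2H-chromen-7-yl)oxy]acetaldehyde | O=CCOc1ccc2ccc(=O)oc2c1OC | intermediate
15 | [3-((2R)-4-methyl-5-oxo-2,5-dihydrofuran-2-yl)prop-1-en-2-yl]chromium dichloride | C=C([Cr](Cl)Cl)C[C@@H]1C=C(C)C(=O)O1 | intermediate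
16 | 7-{[2-hydroxy-3-methylidene-4-[(2R)-4-methyl-5-oxo-2,5-dihydrofuran-2-yl]butyl]oxy}-8-methoxy-2H-chromen-2-one, both carbinol epimers | C=C(C[C@@H]1C=C(C)C(=O)O1)C(O)COc1ccc2ccc(=O)oc2c1OC | intermediate
17 | 8-methoxy-7-{[3-methylidene-4-[(2R)-4-methyl-5-oxo-2,5-dihydrofuran-2-yl]-2-oxobutyl]oxy}-2H-chromen-2-one | C=C(C[C@@H]1C=C(C)C(=O)O1)C(=O)COc1ccc2ccc(=O)oc2c1OC | target

**Step count and risks**

Total steps: 8. Longest linear sequence: 6 (steps 1, 2, 3, 4, 7, 8); steps 5 and 6 form the coumarin branch.

Steps most likely to fail:

Step 3. The Z-iodoenal may isomerise to the E isomer before or during the addition, and the 2-bromoallyl reagent may give poorer facial selectivity than the parent allylborane. The fallback sets out from aldehyde 4. An indium-mediated Barbier addition of 2,3-dibromopropene (In, THF/H2O, rt) should give racemic (Z)-6-bromo-2-iodohepta-2,6-dien-4-ol F1. Dess–Martin oxidation should give (Z)-6-bromo-2-iodohepta-2,6-dien-4-one F2. Corey–Bakshi–Shibata reduction with the (S)-methyloxazaborolidine and catecholborane at −78 °C, the alkenyl group acting as the larger substituent, should then return to the route at alcohol 8.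

Step 4. Oxidative addition may also occur at the alkenyl C–Br bond, the alkenylpalladium species may cyclise onto the bromoalkene before CO inserts, or the carbonate may erode the configuration at the γ-position of the product. The fallback builds the lactone by ring-closing metathesis and sets out from borane 6. Addition to acrolein at −78 °C and the same oxidative work-up of (R)-5-bromohexa-1,5-dien-3-yl diisopinocampheylborinate F3 (not isolated) should give (R)-5-bromohexa-1,5-dien-3-ol F4. Acylation with methacryloyl chloride (Et3N, DMAP, CH2Cl2, 0 °C) should give (R)-5-bromohexa-1,5-dien-3-yl 2-methylprop-2-enoate F5. Ring-closing metathesis with the second-generation Grubbs catalyst RuCl2(H2IMes)(PCy3)(=CHPh) in refluxing CH2Cl2, in which the hindered 2-bromoalkene should stay out of the catalytic cycle, returns to the route at 10.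

Step 7. Insertion of nickel into the 1,1-disubstituted alkenyl bromide may be slow, so that the aryloxyacetaldehyde degrades or is reduced during a long reaction. The fallback sets out from 10 and activates the halide in a separate step. Copper-catalysed halogen exchange (CuI, NaI, trans-N,N'-dimethylcyclohexane-1,2-diamine, dioxane, 110 °C, short reaction time to limit epimerisation) should give (R)-5-(2-iodoprop-2-en-1-yl)-3-methylfuran-2(5H)-one F6. The alkenyl iodide is the standard, fast partner for chromium–nickel couplings at room temperature, and coupling of F6 with 14 (CrCl2, NiCl2 cat., DMSO, rt) returns to the route at 16.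

**Further compounds**

F1 | step 3 | racemic (Z)-6-bromo-2-iodohepta-2,6-dien-4-ol | C=C(Br)CC(O)/C=C(/C)I
F2 | step 3 | (Z)-6-bromo-2-iodohepta-2,6-dien-4-one | C=C(Br)CC(=O)/C=C(/C)I
F3 | step 4 | (R)-5-bromohexa-1,5-dien-3-yl diisopinocampheylborinate | C=C(Br)C[C@@H](OB([C@H]1C[C@H]2C[C@@H]([C@@H]1C)C2(C)C)[C@H]1C[C@H]2C[C@@H]([C@@H]1C)C2(C)C)C=C
F4 | step 4 | (R)-5-bromohexa-1,5-dien-3-ol | C=C(Br)C[C@@H](O)C=C
F5 | step 4 | (R)-5-bromohexa-1,5-dien-3-yl 2-methylprop-2-enoate | C=C(Br)C[C@@H](OC(=O)C(C)=C)C=C
F6 | step 7 | (R)-5-(2-iodoprop-2-en-1-yl)-3-methylfuran-2(5H)-one | C=C(I)C[C@@H]1C=C(C)C(=O)O1
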